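A small charge of Q, 0.34 M against 0.50 M of X in the spring run, still goes flat: Z reads 31.5 % at 30.0 h and 31.7 % at 40.0 h.

| flask | X | Q | temperature | remark | time |
|---|---|---|---|---|---|
| spring | 0.50 M | 0.34 M | 102 °C | run made earlier |  |
| dusk | 0.50 M | 0.75 M | 119 °C | run made earlier |  |
| winter | 0.75 M | 0.50 M | 102 °C | run made earlier |  |
| Friday's | 0.50 M | 0.500 M | 95 °C |  | 40 h |
| Thursday's | 0.50 M | 0.500 M | 125 °C |  | 40 h |
| Monday's | 0.50 M | 0.500 M | 110 °C |  | 40 h |

- spring (time / h: Z / %): 6.00: 16.4; 12.0: 25.5; 20.0: 28.9; 25.0: 30.6; 30.0: 31.5; 40.0: 31.7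
- dusk (time / h: Z / %): 0.833: 23.3; 2.50: 41.2; 5.00: 49.8; 6.00: 51.3; 10.0: 52.9; 12.0: 52.8
- winter (time / h: Z / %): 4.00: 18.5; 10.0: 29.3; 20.0: 34.7; 30.0: 37.1; 40.0: 36.3

(scatter of a reading: 0.5 percentage points)

- the analysis behind the earlier runs scatters by 0.5 percentage points, standard deviation
- a reading or a percentage of Z counts all its forms, free or not

1. the flask that comes out highest in amount of Z, in percent of the X charged, or "all alike" when all lie within 1.5 percentage points (Friday's / Thursday's / Monday's / all alike)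
2. Z at the end, in percent of the X charged, Friday's
3. Z at the end, in percent of the X charged, Thursday's
4. Z at the end, in percent of the X charged, Monday's

The bench rule says that a flat reading marks a flask's end, with the same balance whatever was charged. Counting one X and one Q spent per Z, the last spring reading gives 2.56 M⁻¹ for P, the reaction quotient [Z]/([X][Q]). The last winter reading, from other charges, gives 2.50 M⁻¹.

Since Z/X = P·[Q], my reckoning goes round on the Q left. The first answer is the mean of the spring and dusk plateaus, whose Q charges lie on either side of 0.500 M: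

first answer: 42.3 %

first round: 42.5 %

second round: 42.4 %

The rule's border is time. Flatness came by 30.0 h in the spring run and by 10.0 h in the dusk run, a ratio of 3.00 between 102 °C and 119 °C, though rough, since the Q charges differ. Scaled by it, my estimate puts flatness at 47.2 h for Friday's, later than its 40 h, and at 6.79 h for Thursday's. So I expect Thursday's and Monday's near 42.4 %, with Friday's short of its plateau.

The forecast lets the quotient fall with heat, where mine holds it fixed. It gives 40.7 % for Friday's, 40.1 % for Thursday's and 41.7 % for Monday's: “Monday's comes out highest”.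

Thursday's ends highest at 47.8 %, against 41.3 % for Friday's and 40.3 % for Monday's, and 5.4 percentage points above my reckoning. At 40.0 h Thursday's holds X 5.42 %, Q 9.22 % and L 43.0 %. Its P is 192 M⁻¹, far above 2.56 M⁻¹.

    Z ⇌ L (K = 1.70, k = 8.00 × 10⁻⁶ s⁻¹, Ea = 119 kJ mol⁻¹, ΔH = −52.0 kJ mol⁻¹)
    X ⇌ J (K = 0.890, k = 2.90 × 10⁻⁵ s⁻¹, Ea = 127 kJ mol⁻¹, ΔH = −23.0 kJ mol⁻¹)
    X + Q → Z + D (k = 7.00 × 10⁻⁵ M⁻¹ s⁻¹, Ea = 102 kJ mol⁻¹)
    G ⇌ Z, rate k4*(cs4 - [Z]) while solid is left; crystals form when [Z] > cs4 (solubility = 0.430 M, k = 1.60 × 10⁻⁴ s⁻¹)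
    (constants at 110 °C)

For a neighbour flask, Friday's with 1.2 M of Q, two rounds from 42.4 % with P = 2.56 M⁻¹ give 71.6 %, then 68.3 %. That neighbour flask gives 65.6 %, with a P of 11.9 M⁻¹.

The data were computed for an exercise; the scatter is artificial.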